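**Strategy.** Everything rests on making the aromatic ring (C4a, C5, C6, C7, C8, C8a) by strain-release benzannulation. The feature exploited is its contiguous C5–O, C6–O, C7–C19 array and its fusion at C4a–C8a to the trans C1/C4 cyclohexane ring. A squarate-derived cyclobutenone already holds C5–C8 in that order, and dihydrocarvone supplies C1–C4, C4a and C8a. On heating, the four-membered ring opens at C5–C8 to a dienylketene that closes C8–C8a and tautomerises, giving the fully substituted tetralin in one operation, with only a surplus C8 hydroxyl to remove. The precursor is a 4-cyclohexenyl-4-silyloxy-3-isopropoxy-2-(benzyloxymethyl)cyclobutenone from Shapiro vinyllithium addition to the cyclobutenedione.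

Key step: step 7

**Remarks before the steps**
- Numbering: locants are those of the target (tetralin C1–C8a, side chain C11–C18, C19 on C7, C20 on C4, C17 on C15). The target is 1S,4R,11S,15S.
- Assumption 1: the C14–C17 unit is bought as (R)-3-bromo-2-methylpropan-1-ol; its bromomethyl carbon becomes C14 and its carbinol carbon C16, which corresponds to 15S.
- Assumption 2: in step 14 (R)-DTBM-SEGPHOS is written as the ligand that gives 11S. The sense of induction on this substrate cannot be fixed on paper, and the (S)-ligand replaces it unchanged if the opposite face is attacked.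
- Design choices: C5–O carries tert-butyldimethylsilyl, because the aryl silyl ether must last ten further steps. The surplus C8 oxygen is kept as the triflate through the Lewis acid step, where it blocks the last free ring position. C19 stays a benzyl ether and is opened oxidatively to the aldehyde, so no hydrogenolysis of a doubly benzylic ether is needed.

**Step 1**
Reactants: 1 (R)-carvone
Product: 2 trans-dihydrocarvone, (2R,5R)-2-methyl-5-(prop-1-en-2-yl)cyclohexan-1-one
Conditions: LiBH(s-Bu)3, THF, −78 °C; aq. NH4Cl
Reagents that add atoms: none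
Why: Conjugate (1,4) hydride reduction of the enone by the bulky borohydride leaves the isopropenyl group alone, and axial protonation of the enolate should place the new C2 methyl (future C4/C20) equatorial, trans to the isopropenyl group, which is also the thermodynamic epimer.

**Step 2**
Reactants: 2 trans-dihydrocarvone
Product: 3 (E)-2,4,6-triisopropylbenzenesulfonylhydrazone of 2
Conditions: 2,4,6-(i-Pr)3C6H2SO2NHNH2, HCl (cat.), MeOH, rt; recrystallise
Reagents that add atoms: 2,4,6-tri(propan-2-yl)benzenesulfonohydrazide, NNS(=O)(=O)c1c(C(C)C)cc(C(C)C)cc1C(C)C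
Why: Acid-catalysed hydrazone condensation should give the E isomer with the sulfonamide anti to the methyl-bearing carbon, and crystallisation should remove any cis epimer carried from step 1.

**Step 3**
Reactants: 4 benzyl chloromethyl ether
Product: 5 [(benzyloxy)methyl]tributylstannane
Conditions: Bu3SnH, LiN(i-Pr)2, THF, 0 °C; then 4, −78 °C → rt
Reagents that add atoms: tributyltin hydride, CCCC[SnH](CCCC)CCCC
Why: SN2 displacement of chloride from the reactive chloromethyl ether by the stannyl anion is the standard entry to α-alkoxymethyl stannanes.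

**Step 4**
Reactants: 5 [(benzyloxy)methyl]tributylstannane; 6 diisopropyl squarate
Product: 9 3-[(benzyloxy)methyl]-4-isopropoxycyclobut-3-ene-1,2-dione, via benzyloxymethyllithium 7 (not isolated), via hydroxycyclobutenone adduct 8 (not isolated)
Conditions: n-BuLi, THF, −78 °C; add to 6, THF, −78 °C; then 12 M HCl, −78 °C → rt
Reagents that add atoms: water, O (supplies the oxygen of the new carbonyl)
Why: Tin–lithium exchange gives the α-alkoxy organolithium, which adds 1,2 to one carbonyl of the symmetrical squarate, and acid then ionises the carbinol and hydrolyses the isopropoxy-bearing terminus of the allyl cation, the established route to 3-alkoxy-4-alkylcyclobutenediones.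

**Step 5**
Reactants: 3 trisylhydrazone; 9 cyclobutenedione
Product: 11 2-[(benzyloxy)methyl]-4-hydroxy-3-isopropoxy-4-[(3R,6R)-6-methyl-3-(prop-1-en-2-yl)cyclohex-1-en-1-yl]cyclobut-2-en-1-one (both carbinol epimers), via vinyllithium 10 (not isolated)
Conditions: n-BuLi (2.1 equiv), THF, −78 → 0 °C; then 9, −78 °C; aq. NH4Cl
Reagents that add atoms: none
Why: In the Shapiro reaction the dianion formed at the less substituted α-methylene loses sulfinate and N2 to give the vinyllithium at the future C4a, which adds 1,2 to the ketone-like carbonyl attached to the isopropoxy-bearing carbon and not to the vinylogous ester carbonyl, so that C5–O, C6–O and C7–C19 fall in order; the carbinol configuration is irrelevant because step 7 destroys it.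

**Step 6**
Reactants: 11 hydroxycyclobutenone
Product: 12 tert-butyldimethylsilyl ether of 11 (key-step precursor)
Conditions: TBSOTf, 2,6-lutidine, CH2Cl2, −78 → 0 °C
Reagents that add atoms: tert-butyldimethylsilyl triflate, CC(C)(C)[Si](C)(C)OS(=O)(=O)C(F)(F)F
Why: Silylation of a hindered tertiary alcohol with a silyl triflate and a non-nucleophilic base is routine and masks the C5 oxygen so that only the C8 oxygen emerges free in step 7.

**Step 7**
Reactants: 12 4-cyclohexenyl-4-silyloxycyclobutenone
Product: 15 (1S,4R)-7-(benzyloxymethyl)-5-(tert-butyldimethylsilyloxy)-6-isopropoxy-4-methyl-1-(prop-1-en-2-yl)tetralin-8-ol, via dienylketene 13 (not isolated), via cyclohexadienone 14 (not isolated)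
Conditions: PhMe (degassed, 0.02 M), 110 °C, argon
Reagents that add atoms: none
Why: Heating releases the strain of the cyclobutenone by a conrotatory 4π ring opening that cleaves C5–C8, and the silyloxy donor on C5 turns outward, so the cyclohexenyl group lies cis to the ketene in dienylketene 13. The ketene carbon C8 then bonds to the ring alkene carbon C8a in a thermal disrotatory 6π electrocyclisation, the mode by which the benzene ring is closed, giving cyclohexadienone 14, whose C8a–H shifts to oxygen to aromatise. The closest known reaction is the Moore rearrangement of 4-alkenyl-4-hydroxy- or 4-silyloxycyclobutenones to hydroquinones and their mono-ethers. No stereocentre is created in 15, since the sp3 C8a of 14 is lost on tautomerisation, and C1 and C4 are not touched under neutral conditions. The selectivity needed is regiochemical and torquoselective: the first is fixed by the connectivity of 12 (carbinol C5 next to the isopropoxy carbon C6), the second by the oxygen on C5 and by the cis geometry that the six-membered ring imposes on the C4a=C8a alkene.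

**Step 8**
Reactants: 15 tetralin phenol
Product: 16 C8 triflate of 15
Conditions: Tf2O, pyridine, CH2Cl2, −20 → 0 °C
Reagents that add atoms: triflic anhydride, FC(F)(F)S(=O)(=O)OS(=O)(=O)C(F)(F)F
Why: O-sulfonylation of the hindered phenol prepares C8 for reductive removal and meanwhile leaves no free ring position and a less electron-rich ring for the Lewis acid step that follows.

**Step 9**
Reactants: 16 aryl triflate
Product: 17 homoallylic alcohol, 3-[(1S,4R)-tetralin-1-yl]but-3-en-1-ol with the ring substituents of 16
Conditions: (CH2O)n, Me2AlCl, CH2Cl2, −78 °C → rt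
Reagents that add atoms: formaldehyde (as paraformaldehyde), C=O
Why: The Lewis-acid-promoted carbonyl-ene reaction of formaldehyde with a 1,1-disubstituted alkene should take hydrogen from the methyl group, adding C13 and regenerating the C11=C18 methylene without forming a stereocentre.

**Step 10**
Reactants: 17 triflate alcohol
Product: 18 C8–H homoallylic alcohol
Conditions: Pd(OAc)2, dppf, HCO2H, Et3N, DMF, 80 °C
Reagents that add atoms: none
Why: Palladium-catalysed formate reduction of an aryl triflate (oxidative addition to zerovalent palladium, formate exchange, decarboxylation, C–H reductive elimination) should be fast enough that the neighbouring alkene does not insert.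

**Step 11**
Reactants: 18 homoallylic alcohol
Product: 19 homoallylic iodide (C13–I)
Conditions: I2, PPh3, imidazole, CH2Cl2, 0 °C → rt
Reagents that add atoms: iodine, [I][I]
Why: Appel-type iodination converts the primary alcohol to the iodide by SN2 displacement of an oxyphosphonium leaving group.

**Step 12**
Reactants: 20 (R)-3-bromo-2-methylpropan-1-ol
Product: 21 (R)-(3-bromo-2-methylpropoxy)(tert-butyl)dimethylsilane
Conditions: TBSCl, imidazole, CH2Cl2, rt
Reagents that add atoms: tert-butyldimethylsilyl chloride, CC(C)(C)[Si](C)(C)Cl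
Why: Imidazole-assisted silylation of a primary alcohol is routine and does not touch the purchased C15 stereocentre.

**Step 13**
Reactants: 19 homoallylic iodide; 21 silyl-protected bromide
Product: 23 (1S,4R)-tetralin of 18 bearing at C1 the (6S)-7-(tert-butyldimethylsilyloxy)-6-methylhept-1-en-2-yl chain, via Grignard reagent 22 (not isolated)
Conditions: 21, Mg, THF, rt; then 19, Li2CuCl4 (5 mol %), NMP, THF, −20 → 0 °C
Reagents that add atoms: none
Why: Copper-catalysed alkyl–alkyl cross-coupling of a primary Grignard reagent with a primary iodide (Kumada-type coupling with Li2CuCl4) joins C13 to C14 without touching C15.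

**Step 14**
Reactants: 23 1,1-disubstituted alkene
Product: 25 (11S)-C18 primary alcohol, via pinacol boronate 24 (not isolated)
Conditions: CuCl (5 mol %), (R)-DTBM-SEGPHOS, NaOt-Bu (cat.), HBpin, THF, rt; then NaBO3·4H2O, THF/H2O, rt
Reagents that add atoms: pinacolborane, [H]B1OC(C)(C)C(C)(C)O1 (boron in 24, only hydrogen in 25); sodium perborate, [Na+].[O-]OB=O (the C18 oxygen)
Why: In this copper hydride-catalysed anti-Markovnikov hydroboration, Cu–H adds with copper at terminal C18 and hydrogen at C11 on the face chosen by the chiral bisphosphine (catalyst control, expected to override the weak bias from C1), and σ-bond metathesis with pinacolborane followed by perborate oxidation with retention should give the 11S alcohol.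

**Step 15**
Reactants: 25 C18 alcohol
Product: 26 C18 acetate
Conditions: Ac2O, pyridine, DMAP (cat.), CH2Cl2, rt
Reagents that add atoms: acetic anhydride, CC(=O)OC(C)=O
Why: DMAP-catalysed acylation of the only free hydroxyl installs the acetate of the target.

**Step 16**
Reactants: 26 C19 benzyl ether
Product: 27 C19 aryl aldehyde
Conditions: DDQ, CH2Cl2/pH 7 buffer (10:1), 0 °C → rt
Reagents that add atoms: water, O (the aldehyde oxygen)
Why: DDQ should abstract hydride from the C19 methylene, which is activated by the ether oxygen and by the electron-rich ortho-alkoxyaryl ring (the mechanism of p-methoxybenzyl ether cleavage), and water collapses the oxocarbenium ion to the aldehyde and benzyl alcohol, while the tertiary benzylic C–H bonds, acetate and silyl ethers should react far more slowly.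

**Step 17**
Reactants: 27 aldehyde
Product: 28 C19 carboxylic acid
Conditions: NaClO2, NaH2PO4, 2-methyl-2-butene, t-BuOH/H2O, rt
Reagents that add atoms: sodium chlorite, [Na+].[O-]Cl=O
Why: Pinnick oxidation converts the aldehyde to the acid under buffered conditions, with the alkene scavenging hypochlorous acid so that the electron-rich ring is not chlorinated.

**Step 18**
Reactants: 28 bis-silyl ether acid
Product: 29 C5 phenol, C16 alcohol (C6 isopropyl ether retained)
Conditions: HF·pyridine, pyridine, THF, 0 °C → rt
Reagents that add atoms: none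
Why: Fluoride-driven Si–O cleavage under buffered acidic conditions removes both the alkyl and the aryl silyl ether and should leave the primary acetate and the isopropyl ether untouched.

**Step 19**
Reactants: 29 mono-isopropyl ether
Product: 30 target, CNP0191669.1
Conditions: BCl3, CH2Cl2, −78 → 0 °C; then H2O
Reagents that add atoms: none
Why: BCl3 dealkylation of an aryl isopropyl ether (coordination at the ether oxygen, assisted by chelation with the neighbouring carboxyl and phenol, then loss of the secondary alkyl group as its chloride) proceeds at temperatures at which a primary acetate should survive.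

**Compound list**

1 | (R)-carvone, (5R)-2-methyl-5-(prop-1-en-2-yl)cyclohex-2-en-1-one | C=C(C)[C@@H]1CC=C(C)C(=O)C1 | starting material
2 | trans-dihydrocarvone, (2R,5R)-2-methyl-5-(prop-1-en-2-yl)cyclohexan-1-one | C=C(C)[C@@H]1CC[C@@H](C)C(=O)C1 | intermediate
3 | (E)-2,4,6-triisopropylbenzenesulfonylhydrazone of 2 | C=C(C)[C@@H]1CC[C@@H](C)/C(=N/NS(=O)(=O)c2c(C(C)C)cc(C(C)C)cc2C(C)C)C1 | intermediate
4 | benzyl chloromethyl ether | ClCOCc1ccccc1 | starting material
5 | [(benzyloxy)methyl]tributylstannane | CCCC[Sn](CCCC)(CCCC)COCc1ccccc1 | intermediate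
6 | diisopropyl squarate | CC(C)OC1=C(OC(C)C)C(=O)C1=O | starting material
7 | (benzyloxy)methyllithium | [Li]COCc1ccccc1 | intermediate (not isolated)
8 | 4-[(benzyloxy)methyl]-4-hydroxy-2,3-diisopropoxycyclobut-2-en-1-one (racemic) | CC(C)OC1=C(OC(C)C)C(O)(COCc2ccccc2)C1=O | intermediate (not isolated)
9 | 3-[(benzyloxy)methyl]-4-isopropoxycyclobut-3-ene-1,2-dione | CC(C)OC1=C(COCc2ccccc2)C(=O)C1=O | intermediate
10 | [(3R,6R)-6-methyl-3-(prop-1-en-2-yl)cyclohex-1-en-1-yl]lithium | C=C(C)[C@@H]1CC[C@@H](C)C([Li])=C1 | intermediate (not isolated)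
11 | 2-[(benzyloxy)methyl]-4-hydroxy-3-isopropoxy-4-[(3R,6R)-6-methyl-3-(prop-1-en-2-yl)cyclohex-1-en-1-yl]cyclobut-2-en-1-one, both epimers at the carbinol carbon | C=C(C)[C@@H]1CC[C@@H](C)C(=C1)C2(O)C(=O)C(COCc3ccccc3)=C2OC(C)C | intermediate
12 | tert-butyldimethylsilyl ether of 11 (key-step precursor), both carbinol epimers | C=C(C)[C@@H]1CC[C@@H](C)C(=C1)C2(O[Si](C)(C)C(C)(C)C)C(=O)C(COCc3ccccc3)=C2OC(C)C | intermediate
13 | dienylketene, cyclohexenyl cis to the ketene-bearing carbon on the C5=C6 bond | C=C(C)[C@@H]1CC[C@@H](C)C(=C1)/C(O[Si](C)(C)C(C)(C)C)=C(OC(C)C)\C(COCc2ccccc2)=C=O | intermediate (not isolated)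
14 | bicyclic cyclohexa-2,4-dienone with sp3 C8a–H (C8 ketone, C4a=C5 and C6=C7 alkenes) | C=C(C)[C@@H]1CC[C@@H](C)C2=C(O[Si](C)(C)C(C)(C)C)C(OC(C)C)=C(COCc3ccccc3)C(=O)C12 | intermediate (not isolated)
15 | (1S,4R)-7-(benzyloxymethyl)-5-(tert-butyldimethylsilyloxy)-6-isopropoxy-4-methyl-1-(prop-1-en-2-yl)tetralin-8-ol (key-step product) | C=C(C)[C@@H]1CC[C@@H](C)c2c1c(O)c(COCc3ccccc3)c(OC(C)C)c2O[Si](C)(C)C(C)(C)C | intermediate
16 | C8 trifluoromethanesulfonate of 15 | C=C(C)[C@@H]1CC[C@@H](C)c2c1c(OS(=O)(=O)C(F)(F)F)c(COCc3ccccc3)c(OC(C)C)c2O[Si](C)(C)C(C)(C)C | intermediate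
17 | 3-[(1S,4R)-7-(benzyloxymethyl)-5-(tert-butyldimethylsilyloxy)-6-isopropoxy-4-methyl-8-(triflyloxy)tetralin-1-yl]but-3-en-1-ol | C=C(CCO)[C@@H]1CC[C@@H](C)c2c1c(OS(=O)(=O)C(F)(F)F)c(COCc3ccccc3)c(OC(C)C)c2O[Si](C)(C)C(C)(C)C | intermediate
18 | 3-[(1S,4R)-7-(benzyloxymethyl)-5-(tert-butyldimethylsilyloxy)-6-isopropoxy-4-methyltetralin-1-yl]but-3-en-1-ol | C=C(CCO)[C@@H]1CC[C@@H](C)c2c1cc(COCc3ccccc3)c(OC(C)C)c2O[Si](C)(C)C(C)(C)C | intermediate
19 | iodide of 18 (4-iodobut-1-en-2-yl at C1) | C=C(CCI)[C@@H]1CC[C@@H](C)c2c1cc(COCc3ccccc3)c(OC(C)C)c2O[Si](C)(C)C(C)(C)C | intermediate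
20 | (R)-3-bromo-2-methylpropan-1-ol | BrC[C@H](C)CO | starting material
21 | (R)-(3-bromo-2-methylpropoxy)(tert-butyl)dimethylsilane | BrC[C@H](C)CO[Si](C)(C)C(C)(C)C | intermediate
22 | (R)-[3-(tert-butyldimethylsilyloxy)-2-methylpropyl]magnesium bromide | Br[Mg]C[C@H](C)CO[Si](C)(C)C(C)(C)C | intermediate (not isolated)
23 | (1S,4R)-7-(benzyloxymethyl)-5-(tert-butyldimethylsilyloxy)-6-isopropoxy-4-methyl-1-[(6S)-7-(tert-butyldimethylsilyloxy)-6-methylhept-1-en-2-yl]tetralin | C=C(CCC[C@H](C)CO[Si](C)(C)C(C)(C)C)[C@@H]1CC[C@@H](C)c2c1cc(COCc3ccccc3)c(OC(C)C)c2O[Si](C)(C)C(C)(C)C | intermediate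
24 | (11S)-C18 pinacol boronate of 23 | CC1(C)OB(C[C@@H](CCC[C@H](C)CO[Si](C)(C)C(C)(C)C)[C@@H]2CC[C@@H](C)c3c2cc(COCc4ccccc4)c(OC(C)C)c3O[Si](C)(C)C(C)(C)C)OC1(C)C | intermediate (not isolated)
25 | (2S,6S)-2-[(1S,4R)-7-(benzyloxymethyl)-5-(tert-butyldimethylsilyloxy)-6-isopropoxy-4-methyltetralin-1-yl]-7-(tert-butyldimethylsilyloxy)-6-methylheptan-1-ol (11S,15S) | OC[C@@H](CCC[C@H](C)CO[Si](C)(C)C(C)(C)C)[C@@H]1CC[C@@H](C)c2c1cc(COCc3ccccc3)c(OC(C)C)c2O[Si](C)(C)C(C)(C)C | intermediate
26 | C18 acetate of 25 | CC(=O)OC[C@@H](CCC[C@H](C)CO[Si](C)(C)C(C)(C)C)[C@@H]1CC[C@@H](C)c2c1cc(COCc3ccccc3)c(OC(C)C)c2O[Si](C)(C)C(C)(C)C | intermediate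
27 | C19 aldehyde (7-formyl tetralin; C18 acetate, C5 and C16 silyl ethers, C6 isopropyl ether) | CC(=O)OC[C@@H](CCC[C@H](C)CO[Si](C)(C)C(C)(C)C)[C@@H]1CC[C@@H](C)c2c1cc(C=O)c(OC(C)C)c2O[Si](C)(C)C(C)(C)C | intermediate
28 | C19 carboxylic acid (C18 acetate, C5 and C16 silyl ethers, C6 isopropyl ether) | CC(=O)OC[C@@H](CCC[C@H](C)CO[Si](C)(C)C(C)(C)C)[C@@H]1CC[C@@H](C)c2c1cc(C(=O)O)c(OC(C)C)c2O[Si](C)(C)C(C)(C)C | intermediate
29 | C6 isopropyl ether of the target (free C5 phenol, C16 alcohol, C19 acid) | CC(=O)OC[C@@H](CCC[C@H](C)CO)[C@@H]1CC[C@@H](C)c2c1cc(C(=O)O)c(OC(C)C)c2O | intermediate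
30 | CNP0191669.1, (1S,4R)-1-[(2S,6S)-1-acetoxy-7-hydroxy-6-methylheptan-2-yl]-5,6-dihydroxy-4-methyltetralin-7-carboxylic acid (target locants) | CC(=O)OC[C@@H](CCC[C@H](C)CO)[C@@H]1CC[C@@H](C)c2c1cc(C(=O)O)c(O)c2O | target

**Step count and risk**

Total steps: 19. Longest linear sequence: 16 steps (1, 2, 5–11, 13–19).

The three steps most likely to fail:

Step 14 – the risk is insufficient facial discrimination in the Cu–H insertion, because the catalyst must set C11 next to a bulky C1 centre whose own bias is unknown, so a mixture of C11 epimers may result. Fallback: setting out from 23, an unselective hydroboration with 9-BBN and NaBO3 oxidation would give 25 together with its C11 epimer, the (11R)-alcohol F1. The two diastereomers are separated by chromatography. F1 is recycled by Dess–Martin oxidation to the (11R)-aldehyde F2, equilibration with DBU to its mixture with the (11S)-aldehyde F3, and NaBH4 reduction followed by renewed separation. The fallback comes back to the route at 25.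

Step 7 – the risk is that the bulky silyloxy group and the methyl-flanked cyclohexenyl group retard the 6π closure, so that the ketene is diverted (dimerisation, capture by adventitious nucleophiles), or that the electron-rich silyloxyphenol is oxidised during isolation. Fallback: setting out from 11, the unprotected carbinol is heated in degassed toluene in the classical Moore mode to give the hydroquinone F4. The C8 hydroxyl is meta to the isopropoxy group and should be the more acidic, whereas the C5 hydroxyl is ortho to it and hydrogen-bonded. It is therefore triflated selectively with PhNTf2 and K2CO3 (one equivalent) to the C8 mono-triflate F5, and silylation of the C5 hydroxyl with TBSOTf and 2,6-lutidine comes back to the route at 16.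

Step 16 – the risk is hydride abstraction at the tertiary benzylic C1–H or C4–H, or over-oxidation of the electron-rich ring, competing with abstraction at C19. Fallback: setting out from 26, hydrogenolysis of the benzyl ether (H2, Pd/C, EtOAc) would give the C19 benzylic alcohol F6, and oxidation with MnO2 in CH2Cl2 comes back to the route at 27.

**Further compounds**

F1 | step 14 | (11R)-epimer of alcohol 25 | OC[C@H](CCC[C@H](C)CO[Si](C)(C)C(C)(C)C)[C@@H]1CC[C@@H](C)c2c1cc(COCc3ccccc3)c(OC(C)C)c2O[Si](C)(C)C(C)(C)C
F2 | step 14 | (11R)-C18 aldehyde from F1 | O=C[C@H](CCC[C@H](C)CO[Si](C)(C)C(C)(C)C)[C@@H]1CC[C@@H](C)c2c1cc(COCc3ccccc3)c(OC(C)C)c2O[Si](C)(C)C(C)(C)C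
F3 | step 14 | (11S)-C18 aldehyde | O=C[C@@H](CCC[C@H](C)CO[Si](C)(C)C(C)(C)C)[C@@H]1CC[C@@H](C)c2c1cc(COCc3ccccc3)c(OC(C)C)c2O[Si](C)(C)C(C)(C)C
F4 | step 7 | (1S,4R)-7-(benzyloxymethyl)-6-isopropoxy-4-methyl-1-(prop-1-en-2-yl)tetralin-5,8-diol | C=C(C)[C@@H]1CC[C@@H](C)c2c1c(O)c(COCc3ccccc3)c(OC(C)C)c2O
F5 | step 7 | C8 mono-triflate of F4 (free C5 phenol) | C=C(C)[C@@H]1CC[C@@H](C)c2c1c(OS(=O)(=O)C(F)(F)F)c(COCc3ccccc3)c(OC(C)C)c2O
F6 | step 16 | C19 benzylic alcohol (debenzylated 26) | CC(=O)OC[C@@H](CCC[C@H](C)CO[Si](C)(C)C(C)(C)C)[C@@H]1CC[C@@H](C)c2c1cc(CO)c(OC(C)C)c2O[Si](C)(C)C(C)(C)C
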